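**Plan**

1. Retrosynthetic cuts: the two phenols are masked as methoxymethyl (MOM) ethers; the lactone is opened at O1–C2 to a 2-ene-1,4-diol; C4–C5 is cut back to a C4–boron bond; C3–C4 and the ring B–CH2 bond are then cut together.
2. Enabling feature: C4 sits between the benzylic CH2 of ring B and the alkenyl carbon C3, so CH2–C4 is the former vinyl group of a vinylboronic ester. One conjunctive coupling attaches the ring B aryl group and the C3 alkenyl group to it and leaves boron on C4.
3. Forward order: ring A aldehyde to a Z-iodoalkene (steps 1–4); vanillin to the ring B aryl triflate (steps 5–7); three-component coupling joins the chain (step 8); CH2 insertion and oxidation add C5 (step 9); the lactone, the only ring made, closes last (step 11); the phenols are freed (step 12).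
4. Stereochemistry: C4 (R) is set by the chiral MandyPhos–palladium catalyst in step 8 and carried through the boron homologation with retention. The E-arylidene geometry is set in the iodo-ylide Wittig reaction and kept through lithiation and migration.

Key step: step 8

Assumption: lactone numbering is O1, C2 (C=O), C3 (arylidene carbon), C4 (stereocentre), C5 (OCH2), ring A is the 3-hydroxy-4,5-dimethoxyphenyl ring and ring B the 4-hydroxy-3-methoxyphenyl ring; the (Sp,Sp) enantiomer of MandyPhos is taken, by analogy with simple aryl cases, to give the R boronate, and the mirror-image ligand would be used if the sense proves opposite.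

**Route**

Step 1
Reactants: 1 3-hydroxy-4,5-dimethoxybenzaldehyde
Product: 2 3,4-dimethoxy-5-(methoxymethoxy)benzaldehyde
Conditions: MOMCl, iPr2NEt, CH2Cl2, 0 °C to rt
Reagents that add atoms: chloromethyl methyl ether, COCCl
Why: O-alkylation of the phenol (MOM ether formation) under amine base leaves the aldehyde untouched and gives a phenol mask that tolerates organolithium, palladium and fluoride.

Step 2
Reactants: 2 3,4-dimethoxy-5-(methoxymethoxy)benzaldehyde
Product: 3 ethyl (Z)-2-iodo-3-[3,4-dimethoxy-5-(methoxymethoxy)phenyl]prop-2-enoate (iodine cis to ring A)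
Conditions: Ph3P=CHCO2Et, NIS, CH2Cl2, −20 °C; then K2CO3 and 2, −20 °C to rt
Reagents that add atoms: ethyl (triphenylphosphoranylidene)acetate, CCOC(=O)C=P(c1ccccc1)(c1ccccc1)c1ccccc1; N-iodosuccinimide, O=C1CCC(=O)N1I
Why: One-pot iodination of the stabilised ylide followed by Wittig olefination should place the ester trans to the aryl group, so iodine ends cis to ring A, the geometry that later becomes the E-arylidene.

Step 3
Reactants: 3 ethyl (Z)-2-iodo-3-[3,4-dimethoxy-5-(methoxymethoxy)phenyl]prop-2-enoate
Product: 4 (Z)-2-iodo-3-[3,4-dimethoxy-5-(methoxymethoxy)phenyl]prop-2-en-1-ol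
Conditions: iBu2AlH, CH2Cl2, −78 °C
Reagents that add atoms: none
Why: 1,2-Reduction of the enoate by iBu2AlH at low temperature should give the allylic alcohol without touching the vinylic C–I bond, the alkene geometry or the MOM ether.

Step 4
Reactants: 4 (Z)-2-iodo-3-[3,4-dimethoxy-5-(methoxymethoxy)phenyl]prop-2-en-1-ol
Product: 5 (Z)-[2-iodo-3-[3,4-dimethoxy-5-(methoxymethoxy)phenyl]prop-2-enoxy]triisopropylsilane
Conditions: TIPSCl, imidazole, DMF, rt
Reagents that add atoms: triisopropylsilyl chloride, CC(C)[Si](Cl)(C(C)C)C(C)C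
Why: Silylation of the primary alcohol; the bulky triisopropylsilyl group is chosen because it resists oxygen-to-carbon silyl migration in the derived alkenyllithium and is later removed by fluoride without loss of the MOM ethers.

Step 5
Reactants: 6 vanillin
Product: 7 3-methoxy-4-(methoxymethoxy)benzaldehyde
Conditions: MOMCl, iPr2NEt, CH2Cl2, 0 °C to rt
Reagents that add atoms: chloromethyl methyl ether, COCCl
Why: The same MOM ether formation as in step 1, so that both phenols are unmasked together at the end.

Step 6
Reactants: 7 3-methoxy-4-(methoxymethoxy)benzaldehyde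
Product: 9 3-methoxy-4-(methoxymethoxy)phenol, via aryl formate 8 (not isolated)
Conditions: mCPBA, CH2Cl2, 0 °C to rt; aqueous NaHCO3 wash; then K2CO3 (cat.), MeOH, rt
Reagents that add atoms: 3-chloroperoxybenzoic acid, OOC(=O)c1cccc(Cl)c1
Why: Baeyer–Villiger (Dakin-type) oxidation of the electron-rich benzaldehyde proceeds by aryl migration to the formate, which base-catalysed methanolysis converts to the phenol.

Step 7
Reactants: 9 3-methoxy-4-(methoxymethoxy)phenol
Product: 10 3-methoxy-4-(methoxymethoxy)phenyl trifluoromethanesulfonate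
Conditions: PhNTf2, Et3N, DMAP (cat.), CH2Cl2, rt
Reagents that add atoms: N-phenylbis(trifluoromethanesulfonimide), O=S(=O)(N(c1ccccc1)S(=O)(=O)C(F)(F)F)C(F)(F)F
Why: Sulfonyl transfer to the phenol (triflation) with the mild imide reagent leaves the MOM acetal intact and gives the halide-free electrophile that the coupling needs.

Step 8
Reactants: 5 (Z)-[2-iodo-3-[3,4-dimethoxy-5-(methoxymethoxy)phenyl]prop-2-enoxy]triisopropylsilane; 11 vinylboronic acid pinacol ester; 10 3-methoxy-4-(methoxymethoxy)phenyl trifluoromethanesulfonate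
Product: 14 2-[(2R,3E)-4-[3,4-dimethoxy-5-(methoxymethoxy)phenyl]-1-[3-methoxy-4-(methoxymethoxy)phenyl]-3-[(triisopropylsilyloxy)methyl]but-3-en-2-yl]-4,4,5,5-tetramethyl-1,3,2-dioxaborolane (ring A cis to the boron-bearing carbon), via alkenyllithium 12 (not isolated), via lithium boron ate complex 13 (not isolated)
Conditions: 5, t-BuLi (2.0 equiv), Et2O, −78 °C; 11, −78 °C to rt; solvent exchange to THF; Pd(OAc)2 (3 mol%), (Sp,Sp)-MandyPhos (3.6 mol%), 10, KOSO2CF3, THF, 60 °C
Reagents that add atoms: none
Why: Iodine–lithium exchange occurs with retention of alkene geometry and alkenyllithium 12 adds to boron of 11 to give ate complex 13; zerovalent palladium bearing MandyPhos inserts into the C–O bond of triflate 10 to give a cationic arylpalladium complex of divalent palladium, which binds the unsubstituted vinyl group of 13 and triggers a 1,2-metallate shift of the alkenyl group from boron to the alpha carbon, anti to palladium (C3–C4 formed), and reductive elimination then forms the ring B–CH2 bond. The closest known reaction type is the enantioselective palladium-catalysed conjunctive cross-coupling of vinyl boron ate complexes with aryl triflates, which is known with alkenyl migrating groups, the present one being more substituted. No ring is closed. The C4 stereocentre (R) is controlled by the chiral bisphosphine, which selects the face of the vinyl group that palladium binds, the migration itself being stereospecific. The step needs the metallate shift to outrun direct boron-to-palladium transfer (Suzuki–Miyaura coupling) and needs palladium to activate the vinyl rather than the alkenyl group: the triflate electrophile, with KOSO2CF3 removing iodide as KI, keeps palladium cationic, and the trisubstituted aryl-bearing alkenyl group is too hindered to bind. The migrating sp2 carbon keeps its configuration, so ring A stays cis to C4.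

Step 9
Reactants: 14 the (R)-allylic pinacol boronate
Product: 16 (2R,3E)-4-[3,4-dimethoxy-5-(methoxymethoxy)phenyl]-2-[[3-methoxy-4-(methoxymethoxy)phenyl]methyl]-3-[(triisopropylsilyloxy)methyl]but-3-en-1-ol, via homologated boronate 15 (not isolated)
Conditions: BrCH2Cl, n-BuLi, THF, −78 °C to rt; then NaBO3·4H2O, THF–H2O, rt
Reagents that add atoms: bromochloromethane, ClCBr; sodium perborate tetrahydrate, [Na+].[O-]OB=O.O.O.O.O
Why: Matteson homologation, in which LiCH2Cl adds to boron and the allylic carbon migrates 1,2 with retention to form C4–C5, followed by perborate oxidation of the primary C–B bond, should give the alcohol with the C4 configuration unchanged.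

Step 10
Reactants: 16 the (2R,3E) silyl ether alcohol
Product: 17 (2E,3R)-2-[[3,4-dimethoxy-5-(methoxymethoxy)phenyl]methylidene]-3-[[3-methoxy-4-(methoxymethoxy)phenyl]methyl]butane-1,4-diol
Conditions: Bu4NF, THF, 0 °C to rt
Reagents that add atoms: none
Why: Fluoride-induced desilylation frees the allylic alcohol under basic conditions that spare the MOM ethers and the acid-sensitive cinnamyl-type alcohol.

Step 11
Reactants: 17 the (2E,3R) 2-ene-1,4-diol
Product: 20 (3E,4R)-3-[[3,4-dimethoxy-5-(methoxymethoxy)phenyl]methylidene]-4-[[3-methoxy-4-(methoxymethoxy)phenyl]methyl]oxolan-2-one, via hydroxy enal 18 (not isolated), via lactol 19 (not isolated)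
Conditions: MnO2 (activated, excess), CH2Cl2, rt
Reagents that add atoms: none
Why: MnO2 oxidative lactonisation of a 2-ene-1,4-diol: only the allylic alcohol is oxidised, the C5 hydroxyl adds to the enal to give the five-membered lactol, and this allylic lactol is oxidised to the lactone, which fixes the carbonyl at C2.

Step 12
Reactants: 20 the bis-MOM lactone
Product: 21 (3E,4R)-3-[(3-hydroxy-4,5-dimethoxyphenyl)methylidene]-4-[(4-hydroxy-3-methoxyphenyl)methyl]oxolan-2-one (CNP0187799.1)
Conditions: HCl (about 1 M), MeOH, rt
Reagents that add atoms: none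
Why: Acid-catalysed acetal cleavage transfers the methoxymethyl groups to methanol, which should avoid electrophilic attack of formaldehyde equivalents on the arenes while the lactone, the alkene geometry and the non-enolisable C4 centre persist.

**Compound list**

1 | 3-hydroxy-4,5-dimethoxybenzaldehyde | COc1cc(C=O)cc(O)c1OC | starting material
2 | 3,4-dimethoxy-5-(methoxymethoxy)benzaldehyde | COCOc1cc(C=O)cc(OC)c1OC | intermediate
3 | ethyl (Z)-2-iodo-3-[3,4-dimethoxy-5-(methoxymethoxy)phenyl]prop-2-enoate | CCOC(=O)/C(I)=C/c1cc(OCOC)c(OC)c(OC)c1 | intermediate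
4 | (Z)-2-iodo-3-[3,4-dimethoxy-5-(methoxymethoxy)phenyl]prop-2-en-1-ol | OC/C(I)=C/c1cc(OCOC)c(OC)c(OC)c1 | intermediate
5 | (Z)-[2-iodo-3-[3,4-dimethoxy-5-(methoxymethoxy)phenyl]prop-2-enoxy]triisopropylsilane | CC(C)[Si](OC/C(I)=C/c1cc(OCOC)c(OC)c(OC)c1)(C(C)C)C(C)C | intermediate
6 | vanillin (4-hydroxy-3-methoxybenzaldehyde) | COc1cc(C=O)ccc1O | starting material
7 | 3-methoxy-4-(methoxymethoxy)benzaldehyde | COCOc1ccc(C=O)cc1OC | intermediate
8 | 3-methoxy-4-(methoxymethoxy)phenyl formate | COCOc1ccc(OC=O)cc1OC | intermediate (not isolated)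
9 | 3-methoxy-4-(methoxymethoxy)phenol | COCOc1ccc(O)cc1OC | intermediate
10 | 3-methoxy-4-(methoxymethoxy)phenyl trifluoromethanesulfonate | COCOc1ccc(OS(=O)(=O)C(F)(F)F)cc1OC | intermediate
11 | vinylboronic acid pinacol ester | C=CB1OC(C)(C)C(C)(C)O1 | starting material
12 | [(E)-1-[3,4-dimethoxy-5-(methoxymethoxy)phenyl]-3-(triisopropylsilyloxy)prop-1-en-2-yl]lithium, lithium cis to ring A | [Li]/C(CO[Si](C(C)C)(C(C)C)C(C)C)=C\c1cc(OCOC)c(OC)c(OC)c1 | intermediate (not isolated)
13 | lithium vinyl(alkenyl)(pinacolato)borate, the alkenyl group being that of 12 with boron cis to ring A | [Li+].C=C[B-]1(OC(C)(C)C(C)(C)O1)/C(CO[Si](C(C)C)(C(C)C)C(C)C)=C\c1cc(OCOC)c(OC)c(OC)c1 | intermediate (not isolated)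
14 | 2-[(2R,3E)-4-[3,4-dimethoxy-5-(methoxymethoxy)phenyl]-1-[3-methoxy-4-(methoxymethoxy)phenyl]-3-[(triisopropylsilyloxy)methyl]but-3-en-2-yl]-4,4,5,5-tetramethyl-1,3,2-dioxaborolane | COc1cc(C[C@@H](B2OC(C)(C)C(C)(C)O2)/C(CO[Si](C(C)C)(C(C)C)C(C)C)=C\c2cc(OCOC)c(OC)c(OC)c2)ccc1OCOC | intermediate
15 | 2-[(2R,3E)-4-[3,4-dimethoxy-5-(methoxymethoxy)phenyl]-2-[[3-methoxy-4-(methoxymethoxy)phenyl]methyl]-3-[(triisopropylsilyloxy)methyl]but-3-enyl]-4,4,5,5-tetramethyl-1,3,2-dioxaborolane | COc1cc(C[C@@H](CB2OC(C)(C)C(C)(C)O2)/C(CO[Si](C(C)C)(C(C)C)C(C)C)=C\c2cc(OCOC)c(OC)c(OC)c2)ccc1OCOC | intermediate (not isolated)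
16 | (2R,3E)-4-[3,4-dimethoxy-5-(methoxymethoxy)phenyl]-2-[[3-methoxy-4-(methoxymethoxy)phenyl]methyl]-3-[(triisopropylsilyloxy)methyl]but-3-en-1-ol | COc1cc(C[C@@H](CO)/C(CO[Si](C(C)C)(C(C)C)C(C)C)=C\c2cc(OCOC)c(OC)c(OC)c2)ccc1OCOC | intermediate
17 | (2E,3R)-2-[[3,4-dimethoxy-5-(methoxymethoxy)phenyl]methylidene]-3-[[3-methoxy-4-(methoxymethoxy)phenyl]methyl]butane-1,4-diol | COc1cc(C[C@@H](CO)/C(CO)=C\c2cc(OCOC)c(OC)c(OC)c2)ccc1OCOC | intermediate
18 | (2E,3R)-2-[[3,4-dimethoxy-5-(methoxymethoxy)phenyl]methylidene]-4-hydroxy-3-[[3-methoxy-4-(methoxymethoxy)phenyl]methyl]butanal | COc1cc(C[C@@H](CO)/C(C=O)=C\c2cc(OCOC)c(OC)c(OC)c2)ccc1OCOC | intermediate (not isolated)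
19 | (3E,4R)-3-[[3,4-dimethoxy-5-(methoxymethoxy)phenyl]methylidene]-4-[[3-methoxy-4-(methoxymethoxy)phenyl]methyl]oxolan-2-ol, both configurations at C2 | COc1cc(C[C@H]2COC(O)/C2=C/c2cc(OCOC)c(OC)c(OC)c2)ccc1OCOC | intermediate (not isolated)
20 | (3E,4R)-3-[[3,4-dimethoxy-5-(methoxymethoxy)phenyl]methylidene]-4-[[3-methoxy-4-(methoxymethoxy)phenyl]methyl]oxolan-2-one | COc1cc(C[C@H]2COC(=O)/C2=C/c2cc(OCOC)c(OC)c(OC)c2)ccc1OCOC | intermediate
21 | (3E,4R)-3-[(3-hydroxy-4,5-dimethoxyphenyl)methylidene]-4-[(4-hydroxy-3-methoxyphenyl)methyl]oxolan-2-one | COc1cc(C[C@H]2COC(=O)/C2=C/c2cc(O)c(OC)c(OC)c2)ccc1O | target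

**Step count**

Total steps: 12. Longest linear sequence: 9 steps (steps 1–4 and 8–12); the ring B branch (steps 5–7) is 3 steps.

**Steps most likely to fail**

Step 8. Several processes could erode the coupling:
- iodide left from the exchange may bind palladium and stop alkene activation;
- the alkenyllithium may lose geometry or suffer oxygen-to-carbon silyl migration before it is trapped;
- the hindered alkenyl group may migrate slowly, so that direct boron-to-palladium transfer takes over;
- facial discrimination may be incomplete.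

The fallback sets out from 5 and keeps the same bond formation. Miyaura borylation of 5 (B2pin2, PdCl2(PPh3)2, PPh3, KOPh, toluene, 50 °C) would give the alkenyl pinacol boronate F1, boron cis to ring A. Halide-free vinyllithium, made from Sn(CH=CH2)4 and n-BuLi, would then add to F1 in Et2O to give the same ate complex 13. This reaches 13 without a free alkenyllithium, without iodide and without a scavenger, and the route is rejoined at 13, which is coupled with 10 as in step 8.

Step 9. The hindered secondary allylic boronate may capture LiCH2Cl slowly while the carbenoid decomposes, a pinacol oxygen may migrate in place of carbon, and unhomologated boronate would then be oxidised to a secondary allylic alcohol. The fallback sets out from 14 and splits the insertion into two stages. The more persistent carbenoid LiCHCl2 (CH2Cl2, n-BuLi, THF, −100 °C, then ZnCl2 on warming) would give the alpha-chloro boronate F2, a mixture at the new CHCl carbon with C4 retained. LiBHEt3 would then displace chloride through a hydride ate complex and 1,2-shift. The route is rejoined at 15, which is oxidised with NaBO3·4H2O as before.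

Step 2. Geometric control in the one-pot iodination–olefination may be incomplete, and incomplete iodination of the ylide would give the iodine-free cinnamate. The fallback sets out from 2. A Wittig reaction with Ph3P=CHCHO (toluene, 80 °C) would give the (E)-enal F3. Alpha-iodination (I2, DMAP, K2CO3, THF–H2O) proceeds by conjugate addition of DMAP, iodination of the enolate and elimination, and should give the (Z)-2-iodoenal F4 with the formyl group trans to ring A. Luche reduction (NaBH4, CeCl3·7H2O, MeOH, 0 °C) rejoins the route at 4.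

**Further compounds**

F1 | step 8 | (E)-[3-[3,4-dimethoxy-5-(methoxymethoxy)phenyl]-2-(4,4,5,5-tetramethyl-1,3,2-dioxaborolan-2-yl)prop-2-enoxy]triisopropylsilane, boron cis to ring A | CC(C)[Si](OC/C(B1OC(C)(C)C(C)(C)O1)=C/c1cc(OCOC)c(OC)c(OC)c1)(C(C)C)C(C)C
F2 | step 9 | alpha-chloro homologue of 14: 2-[(3E)-1-chloro-4-[3,4-dimethoxy-5-(methoxymethoxy)phenyl]-2-[[3-methoxy-4-(methoxymethoxy)phenyl]methyl]-3-[(triisopropylsilyloxy)methyl]but-3-enyl]-4,4,5,5-tetramethyl-1,3,2-dioxaborolane, C4 configuration of 14 retained, both configurations at CHCl | COc1cc(C[C@@H](C(Cl)B2OC(C)(C)C(C)(C)O2)/C(CO[Si](C(C)C)(C(C)C)C(C)C)=C\c2cc(OCOC)c(OC)c(OC)c2)ccc1OCOC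
F3 | step 2 | (E)-3-[3,4-dimethoxy-5-(methoxymethoxy)phenyl]prop-2-enal | COCOc1cc(/C=C/C=O)cc(OC)c1OC
F4 | step 2 | (Z)-2-iodo-3-[3,4-dimethoxy-5-(methoxymethoxy)phenyl]prop-2-enal | O=C/C(I)=C/c1cc(OCOC)c(OC)c(OC)c1
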